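**Retrosynthetic overview**

1. The last step is hydrogenolysis of seven benzyl ethers. Unit 1 is the 3-linked eriodictyol unit (C2 R, C3 S, trans); unit 2 is the 8''-linked (2S)-naringenin unit.
2. Key disconnection: ring C of unit 1 (O1, C2, C3, C4, C4a, C8a) is cut at O1–C8a and C4–C4a. This leaves the trans-oxetan-2-one O1–C2–C3–C4(=O) and 3,5-bis(benzyloxy)benzyne, whose two triple-bond carbons become C8a and C4a (four-membered to six-membered ring, ring A brought in by the same event).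
3. Enabling feature: in ring A of unit 1 the ether oxygen O1 and the acyl carbon C4 sit on the neighbouring carbons C8a and C4a, with the C5 oxygen beside C4a. This is the pattern a 3-alkoxyaryne delivers (oxygen nucleophile remote from OR, acyl beside OR), and O1–C2–C3–C4(=O) is a β-hydroxy acid, i.e. a β-lactone.
4. The lactone comes from an auxiliary-controlled anti-aldol (sets C2 and C3 of unit 1) between 3,4-bis(benzyloxy)benzaldehyde and the acetic acid carried on C8'' of tri-O-benzyl-(S)-naringenin. That acid comes from 5,7-dihydroxychromone by asymmetric conjugate arylation (sets C2''), C8'' iodination and Negishi coupling.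
5. Order of ring formation: ring C of unit 2 (chromone to flavanone), then the oxetanone, then ring C of unit 1 fused to the newly attached ring A.

Key step: step 12

Assumption: in step 2 the (R) ligand is taken to deliver the 2S flavanone, by analogy with the sense of aryl addition to cyclic enones; should the rotation of a debenzylated sample not match (S)-naringenin, the (S) ligand would be used.

Abbreviations: Bn = benzyl; Nar8 = (2S)-5,7-bis(benzyloxy)-2-[4-(benzyloxy)phenyl]-4-oxochroman-8-yl.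

**Route**

Step 1
Reactants: 1 5,7-dihydroxy-4H-chromen-4-one
Product: 2 5,7-bis(benzyloxy)-4H-chromen-4-one
Conditions: BnBr, K2CO3, DMF, 60 °C
Reagents that add atoms: benzyl bromide (BrCc1ccccc1)
Why: Williamson etherification, in which warm K2CO3/DMF should also alkylate the hydrogen-bonded 5-OH, and the chromone has no stereocentre to lose.

Step 2
Reactants: 2 5,7-bis(benzyloxy)-4H-chromen-4-one; 3 [4-(benzyloxy)phenyl]boronic acid
Product: 4 (2S)-5,7-bis(benzyloxy)-2-[4-(benzyloxy)phenyl]chroman-4-one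
Conditions: Pd(OCOCF3)2 (5 mol%), (R)-t-BuPyOx (6 mol%), NH4PF6 (30 mol%), H2O (5 equiv), ClCH2CH2Cl, 60 °C
Reagents that add atoms: none
Why: Base-free asymmetric conjugate addition of an arylboronic acid to a chromone through an arylpalladium species of divalent palladium, in which the pyridine-oxazoline ligand selects the face of the C2=C3 bond and sets C2 of unit 2 as S.

Step 3
Reactants: 4 (2S)-5,7-bis(benzyloxy)-2-[4-(benzyloxy)phenyl]chroman-4-one
Product: 5 (2S)-5,7-bis(benzyloxy)-2-[4-(benzyloxy)phenyl]-8-iodochroman-4-one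
Conditions: NIS, DMF, 23 °C, dark
Reagents that add atoms: N-iodosuccinimide (O=C1CCC(=O)N1I)
Why: Electrophilic aromatic iodination of the phloroglucinol-type ring A, expected at C8 because C6 lies between two benzyloxy groups while C8 is flanked by the tied-back ring oxygen; the neutral conditions leave C2 untouched.

Step 4
Reactants: 5 (2S)-5,7-bis(benzyloxy)-2-[4-(benzyloxy)phenyl]-8-iodochroman-4-one; 6 (2-tert-butoxy-2-oxoethyl)zinc bromide
Product: 7 tert-butyl 2-Nar8-acetate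
Conditions: Pd2(dba)3 (2.5 mol%), XPhos (6 mol%), THF, 60 °C
Reagents that add atoms: none
Why: Negishi coupling with a Reformatsky reagent (oxidative addition to zerovalent palladium, transmetalation, reductive elimination), whose weakly basic zinc enolate should tolerate the enolisable ketone and the C2 stereocentre.

Step 5
Reactants: 7 tert-butyl 2-Nar8-acetate
Product: 8 2-Nar8-acetic acid
Conditions: TFA, CH2Cl2, 0 to 23 °C
Reagents that add atoms: none
Why: Acidolysis of the tert-butyl ester with E1 loss of isobutene, conditions under which aryl benzyl ethers and the flavanone should survive.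

Step 6
Reactants: 8 2-Nar8-acetic acid; 9 (R)-4-benzyloxazolidin-2-one
Product: 11 (4R)-4-benzyl-3-(2-Nar8-acetyl)oxazolidin-2-one, via mixed pivalic anhydride 10 (not isolated)
Conditions: PivCl, Et3N, THF, −20 °C; then LiCl, 9, 23 °C
Reagents that add atoms: none
Why: N-Acylation of the oxazolidinone through the mixed anhydride under LiCl/Et3N, which avoids strong base near the flavanone.

Step 7
Reactants: 11 (4R)-4-benzyl-3-(2-Nar8-acetyl)oxazolidin-2-one; 12 3,4-bis(benzyloxy)benzaldehyde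
Product: 14 (4R)-4-benzyl-3-[(2S,3R)-3-[3,4-bis(benzyloxy)phenyl]-3-hydroxy-2-Nar8-propanoyl]oxazolidin-2-one, via silyl ether 13 (not isolated)
Conditions: MgCl2 (0.2 equiv), Et3N, TMSCl, EtOAc, 23 °C; then 1 M HCl, THF
Reagents that add atoms: none
Why: Magnesium-catalysed anti-selective Evans aldol by soft enolisation, in which the chelated Z-enolate is attacked through a boat transition state on the face opposite the auxiliary benzyl group (setting chain C2 as S and C3 as R, the later C3 and C2 of unit 1) and silylation of the aldolate by TMSCl blocks retro-aldol.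

Step 8
Reactants: 14 (4R)-4-benzyl-3-[(2S,3R)-3-[3,4-bis(benzyloxy)phenyl]-3-hydroxy-2-Nar8-propanoyl]oxazolidin-2-one
Product: 16 (2S,3R)-3-[3,4-bis(benzyloxy)phenyl]-3-hydroxy-2-Nar8-propanoic acid, via peroxy acid 15 (not isolated)
Conditions: LiOH, H2O2, THF/H2O, 0 °C; then Na2SO3; then HCl to pH 3
Reagents that add atoms: hydrogen peroxide (OO)
Why: Hydroperoxide cleavage of the exocyclic imide carbonyl followed by sulfite reduction of the peracid, a weakly basic method that should free the acid and the auxiliary without touching either new stereocentre.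

Step 9
Reactants: 16 (2S,3R)-3-[3,4-bis(benzyloxy)phenyl]-3-hydroxy-2-Nar8-propanoic acid
Product: 18 (3S,4R)-4-[3,4-bis(benzyloxy)phenyl]-3-Nar8-oxetan-2-one, via mixed sulfonic anhydride 17 (not isolated)
Conditions: PhSO2Cl, pyridine, 0 °C; rapid filtration through Florisil, used at once
Reagents that add atoms: none
Why: β-Lactonisation by carboxyl activation (4-exo-trig attack of the hydroxyl on the mixed anhydride), which retains the carbinol configuration so that the anti acid should give the trans lactone.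

Step 10
Reactants: 19 3,5-bis(benzyloxy)phenol
Product: 20 3,5-bis(benzyloxy)-2-bromophenol
Conditions: NBS, CH2Cl2, −78 °C
Reagents that add atoms: N-bromosuccinimide (O=C1CCC(=O)N1Br)
Why: Electrophilic bromination ortho to the free hydroxyl at low temperature, the position between OH and OBn being less hindered than the one between the two benzyloxy groups.

Step 11
Reactants: 20 3,5-bis(benzyloxy)-2-bromophenol
Product: 23 3,5-bis(benzyloxy)-2-(trimethylsilyl)phenyl trifluoromethanesulfonate, via aryl silyl ether 21 (not isolated), via lithium phenoxide 22 (not isolated)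
Conditions: HMDS, THF, 70 °C; concentrate; n-BuLi, THF, −100 to −78 °C; then Tf2O, −100 to −78 °C
Reagents that add atoms: hexamethyldisilazane (C[Si](C)(C)N[Si](C)(C)C); trifluoromethanesulfonic anhydride (O=S(=O)(OS(=O)(=O)C(F)(F)F)C(F)(F)F)
Why: O-Silylation, bromine–lithium exchange and 1,3 O-to-C silyl shift (retro-Brook rearrangement) should place the silyl group ortho to the phenoxide, which is then triflated to give the 2-(trimethylsilyl)aryl triflate.

Step 12
Reactants: 18 (3S,4R)-4-[3,4-bis(benzyloxy)phenyl]-3-Nar8-oxetan-2-one; 23 3,5-bis(benzyloxy)-2-(trimethylsilyl)phenyl trifluoromethanesulfonate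
Product: 27 (2R,3S)-5,7-bis(benzyloxy)-2-[3,4-bis(benzyloxy)phenyl]-3-Nar8-chroman-4-one, via aryne 24 (not isolated), via alkoxide ester 25 (not isolated), via aryl anion 26 (not isolated)
Conditions: KF (3 equiv), 18-crown-6 (3 equiv), KOCH2CF3 (0.2 equiv), THF, 0 to 23 °C
Reagents that add atoms: none
Why: Proposed new method: fluoride releases 3,5-bis(benzyloxy)benzyne 24 from 23 while catalytic trifluoroethoxide opens the strained lactone 18 at its acyl carbon to alkoxide ester 25; the alkoxide oxygen adds to the aryne carbon remote from the neighbouring benzyloxy group (aryne distortion and inductive stabilisation put the charge beside that oxygen), and aryl anion 26 attacks the pendant trifluoroethyl ester in a 6-exo-trig acyl substitution that closes ring C (O1–C8a first, then C4a–C4) and returns trifluoroethoxide. The closest known reactions are the insertion of arynes into the N–C(O) bond of β-lactams (ring expansion to 2,3-dihydroquinolin-4-ones), the acyl-alkylation of arynes with β-keto esters and the annulation of arynes with 2-hydroxybenzoates to xanthones. No bond to C2 or C3 is broken, so both stereocentres should be carried over from the lactone (its C4 becomes C2, its C3 stays C3), and the trans-2,3-diaryl arrangement is also the thermodynamic one. The step needs regioselectivity at the aryne, secured by the 3-benzyloxy group, and O-arylation faster than retro-aldol cleavage of 25, which the high rate of alkoxide addition to arynes, the weakly coordinating medium and the low temperature should favour.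

Step 13
Reactants: 27 (2R,3S)-5,7-bis(benzyloxy)-2-[3,4-bis(benzyloxy)phenyl]-3-Nar8-chroman-4-one
Product: 28 (2R,3S)-2-(3,4-dihydroxyphenyl)-5,7-dihydroxy-3-[(2S)-5,7-dihydroxy-2-(4-hydroxyphenyl)-4-oxochroman-8-yl]chroman-4-one
Conditions: H2 (1 atm), 10% Pd/C, THF/MeOH, 23 °C
Reagents that add atoms: none
Why: Hydrogenolysis of the seven aryl benzyl ethers under neutral conditions, which should leave the three stereocentres and both ketones untouched if stopped at full debenzylation.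

**Compound list**

1 | 5,7-dihydroxy-4H-chromen-4-one | O=c1ccoc2cc(O)cc(O)c12 | starting material
2 | 5,7-bis(benzyloxy)-4H-chromen-4-one | O=c1ccoc2cc(OCc3ccccc3)cc(OCc3ccccc3)c12 | intermediate
3 | [4-(benzyloxy)phenyl]boronic acid | OB(O)c1ccc(OCc2ccccc2)cc1 | starting material
4 | (2S)-5,7-bis(benzyloxy)-2-[4-(benzyloxy)phenyl]chroman-4-one | O=C1C[C@@H](c2ccc(OCc3ccccc3)cc2)Oc2cc(OCc3ccccc3)cc(OCc3ccccc3)c12 | intermediate
5 | (2S)-5,7-bis(benzyloxy)-2-[4-(benzyloxy)phenyl]-8-iodochroman-4-one | O=C1C[C@@H](c2ccc(OCc3ccccc3)cc2)Oc2c(I)c(OCc3ccccc3)cc(OCc3ccccc3)c12 | intermediate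
6 | (2-tert-butoxy-2-oxoethyl)zinc bromide | CC(C)(C)OC(=O)C[Zn]Br | starting material
7 | tert-butyl 2-Nar8-acetate | O=C1C[C@@H](c2ccc(OCc3ccccc3)cc2)Oc2c(CC(=O)OC(C)(C)C)c(OCc3ccccc3)cc(OCc3ccccc3)c12 | intermediate
8 | 2-Nar8-acetic acid | O=C1C[C@@H](c2ccc(OCc3ccccc3)cc2)Oc2c(CC(=O)O)c(OCc3ccccc3)cc(OCc3ccccc3)c12 | intermediate
9 | (R)-4-benzyloxazolidin-2-one | O=C1N[C@H](Cc2ccccc2)CO1 | starting material
10 | mixed anhydride of 8 with pivalic acid | O=C1C[C@@H](c2ccc(OCc3ccccc3)cc2)Oc2c(CC(=O)OC(=O)C(C)(C)C)c(OCc3ccccc3)cc(OCc3ccccc3)c12 | intermediate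
11 | (4R)-4-benzyl-3-(2-Nar8-acetyl)oxazolidin-2-one | O=C1C[C@@H](c2ccc(OCc3ccccc3)cc2)Oc2c(CC(=O)N3C(=O)OC[C@H]3Cc3ccccc3)c(OCc3ccccc3)cc(OCc3ccccc3)c12 | intermediate
12 | 3,4-bis(benzyloxy)benzaldehyde | O=Cc1ccc(OCc2ccccc2)c(OCc2ccccc2)c1 | starting material
13 | O-trimethylsilyl ether of 14 | O=C1C[C@@H](c2ccc(OCc3ccccc3)cc2)Oc2c([C@H](C(=O)N3C(=O)OC[C@H]3Cc3ccccc3)[C@@H](O[Si](C)(C)C)c3ccc(OCc4ccccc4)c(OCc4ccccc4)c3)c(OCc3ccccc3)cc(OCc3ccccc3)c12 | intermediate
14 | (4R)-4-benzyl-3-[(2S,3R)-3-[3,4-bis(benzyloxy)phenyl]-3-hydroxy-2-Nar8-propanoyl]oxazolidin-2-one | O=C1C[C@@H](c2ccc(OCc3ccccc3)cc2)Oc2c([C@H](C(=O)N3C(=O)OC[C@H]3Cc3ccccc3)[C@@H](O)c3ccc(OCc4ccccc4)c(OCc4ccccc4)c3)c(OCc3ccccc3)cc(OCc3ccccc3)c12 | intermediate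
15 | (2S,3R)-3-[3,4-bis(benzyloxy)phenyl]-3-hydroxy-2-Nar8-propaneperoxoic acid | O=C1C[C@@H](c2ccc(OCc3ccccc3)cc2)Oc2c([C@H](C(=O)OO)[C@@H](O)c3ccc(OCc4ccccc4)c(OCc4ccccc4)c3)c(OCc3ccccc3)cc(OCc3ccccc3)c12 | intermediate
16 | (2S,3R)-3-[3,4-bis(benzyloxy)phenyl]-3-hydroxy-2-Nar8-propanoic acid | O=C1C[C@@H](c2ccc(OCc3ccccc3)cc2)Oc2c([C@H](C(=O)O)[C@@H](O)c3ccc(OCc4ccccc4)c(OCc4ccccc4)c3)c(OCc3ccccc3)cc(OCc3ccccc3)c12 | intermediate
17 | mixed anhydride of 16 with benzenesulfonic acid | O=C1C[C@@H](c2ccc(OCc3ccccc3)cc2)Oc2c([C@H](C(=O)OS(=O)(=O)c3ccccc3)[C@@H](O)c3ccc(OCc4ccccc4)c(OCc4ccccc4)c3)c(OCc3ccccc3)cc(OCc3ccccc3)c12 | intermediate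
18 | (3S,4R)-4-[3,4-bis(benzyloxy)phenyl]-3-Nar8-oxetan-2-one (trans) | O=C1C[C@@H](c2ccc(OCc3ccccc3)cc2)Oc2c([C@@H]3C(=O)O[C@H]3c3ccc(OCc4ccccc4)c(OCc4ccccc4)c3)c(OCc3ccccc3)cc(OCc3ccccc3)c12 | intermediate
19 | 3,5-bis(benzyloxy)phenol | Oc1cc(OCc2ccccc2)cc(OCc2ccccc2)c1 | starting material
20 | 3,5-bis(benzyloxy)-2-bromophenol | Oc1cc(OCc2ccccc2)cc(OCc2ccccc2)c1Br | intermediate
21 | [3,5-bis(benzyloxy)-2-bromophenoxy]trimethylsilane | C[Si](C)(C)Oc1cc(OCc2ccccc2)cc(OCc2ccccc2)c1Br | intermediate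
22 | lithium 3,5-bis(benzyloxy)-2-(trimethylsilyl)phenoxide | [Li+].[O-]c1cc(OCc2ccccc2)cc(OCc2ccccc2)c1[Si](C)(C)C | intermediate
23 | 3,5-bis(benzyloxy)-2-(trimethylsilyl)phenyl trifluoromethanesulfonate | C[Si](C)(C)c1c(OS(=O)(=O)C(F)(F)F)cc(OCc2ccccc2)cc1OCc1ccccc1 | intermediate
24 | 3,5-bis(benzyloxy)benzyne (1,2-didehydro-3,5-bis(benzyloxy)benzene) | C1#CC(OCc2ccccc2)=CC(OCc2ccccc2)=C1 | intermediate
25 | potassium alkoxide of 2,2,2-trifluoroethyl (2S,3R)-3-[3,4-bis(benzyloxy)phenyl]-3-hydroxy-2-Nar8-propanoate | [K+].O=C1C[C@@H](c2ccc(OCc3ccccc3)cc2)Oc2c([C@H](C(=O)OCC(F)(F)F)[C@@H]([O-])c3ccc(OCc4ccccc4)c(OCc4ccccc4)c3)c(OCc3ccccc3)cc(OCc3ccccc3)c12 | intermediate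
26 | potassium aryl anion: 25 O-arylated by 24, carbanion at the ring carbon between the new ether oxygen and a benzyloxy group | [K+].O=C1C[C@@H](c2ccc(OCc3ccccc3)cc2)Oc2c([C@H](C(=O)OCC(F)(F)F)[C@@H](Oc3cc(OCc4ccccc4)cc(OCc4ccccc4)[c-]3)c3ccc(OCc4ccccc4)c(OCc4ccccc4)c3)c(OCc3ccccc3)cc(OCc3ccccc3)c12 | intermediate
27 | (2R,3S)-5,7-bis(benzyloxy)-2-[3,4-bis(benzyloxy)phenyl]-3-Nar8-chroman-4-one (hepta-O-benzyl ether of the target) | O=C1C[C@@H](c2ccc(OCc3ccccc3)cc2)Oc2c([C@@H]3C(=O)c4c(OCc5ccccc5)cc(OCc5ccccc5)cc4O[C@H]3c3ccc(OCc4ccccc4)c(OCc4ccccc4)c3)c(OCc3ccccc3)cc(OCc3ccccc3)c12 | intermediate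
28 | (2R,3S)-2-(3,4-dihydroxyphenyl)-5,7-dihydroxy-3-[(2S)-5,7-dihydroxy-2-(4-hydroxyphenyl)-4-oxochroman-8-yl]chroman-4-one | O=C1C[C@@H](c2ccc(O)cc2)Oc2c1c(O)cc(O)c2[C@@H]1C(=O)c2c(O)cc(O)cc2O[C@H]1c1ccc(O)c(O)c1 | target

**Step count and risks**

Total steps: 13. Longest linear sequence: 11 (steps 1 to 9, 12, 13); steps 10 and 11 form the side branch to the aryne precursor.

Most likely to fail:

1. Step 12 (proposed new method). Several processes could defeat it:
   - retro-aldol fragmentation of the ring-opened alkoxide before it is arylated;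
   - base-induced β-elimination or loss of carbon dioxide from the electron-rich 4-aryl lactone;
   - protonation of the aryl anion before acyl transfer;
   - retro-oxa-Michael opening of either chromanone under the basic fluoride.

   Each would erode configuration at C2 or C2'' or stop at an open-chain product. The fallback uses known reaction types only, sets out from 8 and returns at 27. Acid 8 is N-acylated (PivCl, Et3N, LiCl) onto (S)-4-benzyloxazolidin-2-one F1 to give the imide F2. Its dibutylboron enolate (Bu2BOTf, i-Pr2NEt, CH2Cl2, −78 °C) should add to 12 in an Evans syn-aldol to give the (2S,3S) adduct F3. LiOH/H2O2 should give the syn acid F4. Intermolecular C–O addition of this carboxylic acid to aryne 24 (from 23, CsF, THF, 65 °C) should give the 2-hydroxyaryl ketone F5, with the acyl group beside the benzyloxy group. Mitsunobu ring closure (PPh3, DIAD, THF, 0 °C) inverts the carbinol carbon and should give 27.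

2. Step 7. The hindered, acidic arylacetyl imide may react with poor facial or anti/syn selectivity, or epimerise at the α-carbon under Et3N. The fallback sets out from 11 and returns at 27, and relies only on the carbinol centre. The Bu2BOTf/i-Pr2NEt syn-aldol of 11 with 12 should give the (2R,3R) adduct F6, whose carbinol carbon already has the configuration needed for C2. LiOH/H2O2 should give acid F7, and PhSO2Cl/pyridine the cis lactone F8. The conditions of step 12 should give the cis chromanone F9. Catalytic DBU (CH2Cl2, 0 °C) should then epimerise C3, which lies between the ketone and the aryl group, to the more stable trans isomer 27.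

3. Step 2. Conjugate addition to the electron-rich, 5-substituted chromone may be slow or poorly face-selective. The fallback sets out from 19 and returns at 4, building ring C of unit 2 from a preformed stereocentre. Ethyl 3-[4-(benzyloxy)phenyl]-3-oxopropanoate F10 (purchased) is hydrogenated (RuCl2[(S)-BINAP], H2, EtOH) to the (R) hydroxy ester F11. Mitsunobu etherification with 19 (PPh3, DIAD) inverts it to the (S) aryl ether F12. LiOH gives acid F13. Trifluoroacetic anhydride should then close the ring by intramolecular Friedel–Crafts acylation at either of the two equivalent positions ortho to the ether oxygen, giving 4.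

Further compounds

F1 | step 12 | (S)-4-benzyloxazolidin-2-one (purchased) | O=C1N[C@@H](Cc2ccccc2)CO1
F2 | step 12 | (4S)-4-benzyl-3-(2-Nar8-acetyl)oxazolidin-2-one | O=C1C[C@@H](c2ccc(OCc3ccccc3)cc2)Oc2c(CC(=O)N3C(=O)OC[C@@H]3Cc3ccccc3)c(OCc3ccccc3)cc(OCc3ccccc3)c12
F3 | step 12 | (4S)-4-benzyl-3-[(2S,3S)-3-[3,4-bis(benzyloxy)phenyl]-3-hydroxy-2-Nar8-propanoyl]oxazolidin-2-one | O=C1C[C@@H](c2ccc(OCc3ccccc3)cc2)Oc2c([C@H](C(=O)N3C(=O)OC[C@@H]3Cc3ccccc3)[C@H](O)c3ccc(OCc4ccccc4)c(OCc4ccccc4)c3)c(OCc3ccccc3)cc(OCc3ccccc3)c12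
F4 | step 12 | (2S,3S)-3-[3,4-bis(benzyloxy)phenyl]-3-hydroxy-2-Nar8-propanoic acid | O=C1C[C@@H](c2ccc(OCc3ccccc3)cc2)Oc2c([C@H](C(=O)O)[C@H](O)c3ccc(OCc4ccccc4)c(OCc4ccccc4)c3)c(OCc3ccccc3)cc(OCc3ccccc3)c12
F5 | step 12 | (2S,3S)-1-[2,4-bis(benzyloxy)-6-hydroxyphenyl]-3-[3,4-bis(benzyloxy)phenyl]-3-hydroxy-2-Nar8-propan-1-one | O=C1C[C@@H](c2ccc(OCc3ccccc3)cc2)Oc2c([C@H](C(=O)c3c(O)cc(OCc4ccccc4)cc3OCc3ccccc3)[C@H](O)c3ccc(OCc4ccccc4)c(OCc4ccccc4)c3)c(OCc3ccccc3)cc(OCc3ccccc3)c12
F6 | step 7 | (4R)-4-benzyl-3-[(2R,3R)-3-[3,4-bis(benzyloxy)phenyl]-3-hydroxy-2-Nar8-propanoyl]oxazolidin-2-one | O=C1C[C@@H](c2ccc(OCc3ccccc3)cc2)Oc2c([C@@H](C(=O)N3C(=O)OC[C@H]3Cc3ccccc3)[C@@H](O)c3ccc(OCc4ccccc4)c(OCc4ccccc4)c3)c(OCc3ccccc3)cc(OCc3ccccc3)c12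
F7 | step 7 | (2R,3R)-3-[3,4-bis(benzyloxy)phenyl]-3-hydroxy-2-Nar8-propanoic acid | O=C1C[C@@H](c2ccc(OCc3ccccc3)cc2)Oc2c([C@@H](C(=O)O)[C@@H](O)c3ccc(OCc4ccccc4)c(OCc4ccccc4)c3)c(OCc3ccccc3)cc(OCc3ccccc3)c12
F8 | step 7 | (3R,4R)-4-[3,4-bis(benzyloxy)phenyl]-3-Nar8-oxetan-2-one (cis) | O=C1C[C@@H](c2ccc(OCc3ccccc3)cc2)Oc2c([C@H]3C(=O)O[C@H]3c3ccc(OCc4ccccc4)c(OCc4ccccc4)c3)c(OCc3ccccc3)cc(OCc3ccccc3)c12
F9 | step 7 | (2R,3R)-5,7-bis(benzyloxy)-2-[3,4-bis(benzyloxy)phenyl]-3-Nar8-chroman-4-one (cis) | O=C1C[C@@H](c2ccc(OCc3ccccc3)cc2)Oc2c([C@H]3C(=O)c4c(OCc5ccccc5)cc(OCc5ccccc5)cc4O[C@H]3c3ccc(OCc4ccccc4)c(OCc4ccccc4)c3)c(OCc3ccccc3)cc(OCc3ccccc3)c12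
F10 | step 2 | ethyl 3-[4-(benzyloxy)phenyl]-3-oxopropanoate (purchased) | CCOC(=O)CC(=O)c1ccc(OCc2ccccc2)cc1
F11 | step 2 | ethyl (3R)-3-[4-(benzyloxy)phenyl]-3-hydroxypropanoate | CCOC(=O)C[C@@H](O)c1ccc(OCc2ccccc2)cc1
F12 | step 2 | ethyl (3S)-3-[3,5-bis(benzyloxy)phenoxy]-3-[4-(benzyloxy)phenyl]propanoate | CCOC(=O)C[C@H](Oc1cc(OCc2ccccc2)cc(OCc2ccccc2)c1)c1ccc(OCc2ccccc2)cc1
F13 | step 2 | (3S)-3-[3,5-bis(benzyloxy)phenoxy]-3-[4-(benzyloxy)phenyl]propanoic acid | OC(=O)C[C@H](Oc1cc(OCc2ccccc2)cc(OCc2ccccc2)c1)c1ccc(OCc2ccccc2)cc1
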